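**Retrosynthetic overview**

- Target 12 comes from boronic acid 11 by oxidation of the C1–B bond. The C1 oxygen is introduced last, so the free hydroxyl needs no protecting group to be told apart from the two methyl ethers.
- 11 comes from 3,5-dimethoxybenzyne 8, heneicosylmagnesium bromide 5 and trimethyl borate 6: the C6–C1' bond and the C1–B bond are made in one flask across the aryne triple bond.
- The strategy rests on one feature of the single benzene ring: the neighbouring carbons C6 (heneicosyl) and C1 (hydroxyl) sit directly beside the C2 methoxy group. An aryne flanked by methoxy takes up exactly this pair, the nucleophile at the far carbon (C6) and the electrophile at the carbon next to methoxy (C1).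
- The aryne precursor 3 comes from 3,5-dimethoxyphenol 1 by O-sulfonylation and then iodination at the carbon between the sulfonate and one methoxy group.
- No ring is formed; the benzene ring of 1 is carried through unchanged.

Key step: step 4

Assumption: a magnesiated aryl triflate is expected to lose triflate already at −78 °C, while isopropylmagnesium reagent is still present and the long-chain Grignard reagent is out of solution; the leaving group is therefore a 4-chlorobenzenesulfonate, whose ortho-magnesiated form should persist at −78 °C and release the aryne only on warming, and it is installed before the iodine so that the two methoxy groups alone steer the iodination.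

**Route**

Step 1
Reactants: 1 3,5-dimethoxyphenol
Product: 2 3,5-dimethoxyphenyl 4-chlorobenzenesulfonate
Conditions: 4-ClC6H4SO2Cl (1.1 equiv), Et3N (1.5 equiv), DMAP (cat.), CH2Cl2, 0 °C to rt
Reagents that add atoms: 4-chlorobenzenesulfonyl chloride, O=S(=O)(Cl)c1ccc(Cl)cc1
Why: O-sulfonylation of a phenol under amine base with DMAP catalysis is routine, and masking the hydroxyl first removes its para-directing pull toward the carbon between the two methoxy groups in the next step.

Step 2
Reactants: 2 3,5-dimethoxyphenyl 4-chlorobenzenesulfonate
Product: 3 2-iodo-3,5-dimethoxyphenyl 4-chlorobenzenesulfonate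
Conditions: NIS (1.05 equiv), CF3CO2H (cat.), MeCN, 0 °C to rt, dark
Reagents that add atoms: N-iodosuccinimide, O=C1CCC(=O)N1I
Why: electrophilic aromatic iodination of a 1-substituted 3,5-dimethoxybenzene should go to C2, para to one methoxy group and ortho to the other, as halogenation of 3,5-dimethoxytoluene and 1-bromo-3,5-dimethoxybenzene does, while the carbon flanked by both methoxy groups and the deactivated chlorophenyl ring are left alone.

Step 3
Reactants: 4 1-bromoheneicosane
Product: 5 heneicosylmagnesium bromide
Conditions: Mg turnings, I2 (cat.), THF, 45 °C, slow addition of 4; titrated and kept as a solution at 25–30 °C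
Reagents that add atoms: magnesium, [Mg]
Why: Grignard formation by insertion of magnesium into a primary C–Br bond is reliable, and slow addition at 45 °C should hold Wurtz coupling down and keep the long-chain reagent dissolved.

Step 4
Reactants: 3 2-iodo-3,5-dimethoxyphenyl 4-chlorobenzenesulfonate, 5 heneicosylmagnesium bromide, 6 trimethyl borate
Product: 11 (2-heneicosyl-4,6-dimethoxyphenyl)boronic acid, via arylmagnesium chloride 7 (not isolated), via 3,5-dimethoxybenzyne 8 (not isolated), via arylmagnesium bromide 9 (not isolated), via dimethyl arylboronate 10 (not isolated)
Conditions: 3, iPrMgCl·LiCl (1.05 equiv), THF, −78 °C, 45 min; cannula slowly into 5 (1.5 equiv), THF, 20 °C, 1 h; 6 (4 equiv), 0 °C to rt; aq NH4Cl; crude 11 taken on at once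
Reagents that add atoms: trimethyl borate 6, COB(OC)OC; water, O
Why: Iodine–magnesium exchange at the carbon between the sulfonate and a methoxy group should be fast at −78 °C, and arylmagnesium 7 keeps its arenesulfonate at that temperature, so the isopropyl reagent is spent before any aryne exists. On transfer into the solution of 5 at 20 °C, 7 expels magnesium 4-chlorobenzenesulfonate to give aryne 8, the primary alkylmagnesium adds across the strained triple bond (carbomagnesiation), and the new arylmagnesium 9 is captured by B(OMe)3 as boronate 10, which hydrolyses to 11 on work-up. The closest known reaction type is the addition of Grignard or organolithium reagents to 3-methoxyarynes released from 2-magnesiated aryl sulfonates or 1,2-dihaloarenes, followed by electrophilic quench of the resulting aryl metal; trapping an arylmagnesium halide with a trialkyl borate is standard. No ring is closed and no stereocentre is formed. The selectivity needed is regiochemical, carbon at the future C6 and magnesium at the future C1: the methoxy group beside the triple bond distorts the aryne so that the far carbon has the wider internal angle and is the better electrophile, and attack there leaves the negative charge in the in-plane orbital next to the electron-withdrawing C–O bond, where oxygen can also coordinate magnesium, while the second methoxy group, para to that carbanion, has little say. Slow inverse addition into an excess of dissolved 5 keeps aryl magnesium species from competing for the aryne, and an excess of B(OMe)3 guards against double arylation at boron.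

Step 5
Reactants: 11 (2-heneicosyl-4,6-dimethoxyphenyl)boronic acid
Product: 12 6-n-heneicosyl-2,4-dimethoxyphenol
Conditions: 30% aq H2O2, 2 M aq NaOH, THF, 0 °C, short reaction time; aq Na2S2O3, then dilute HCl to pH 5
Reagents that add atoms: hydrogen peroxide, OO
Why: oxidation of an arylboronic acid with alkaline hydrogen peroxide proceeds by addition of hydroperoxide to boron, 1,2-shift of the aryl group from boron to oxygen and hydrolysis of the borate, so the hydroxyl should appear only at C1 and both methyl ethers stay untouched.

**Compound list**

1 | 3,5-dimethoxyphenol | COc1cc(O)cc(OC)c1 | starting material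
2 | 3,5-dimethoxyphenyl 4-chlorobenzenesulfonate | COc1cc(OC)cc(OS(=O)(=O)c2ccc(Cl)cc2)c1 | intermediate
3 | 2-iodo-3,5-dimethoxyphenyl 4-chlorobenzenesulfonate | COc1cc(OC)c(I)c(OS(=O)(=O)c2ccc(Cl)cc2)c1 | intermediate
4 | 1-bromoheneicosane | CCCCCCCCCCCCCCCCCCCCCBr | starting material
5 | heneicosylmagnesium bromide | CCCCCCCCCCCCCCCCCCCCC[Mg]Br | intermediate
6 | trimethyl borate | COB(OC)OC | starting material
7 | [2-(4-chlorophenylsulfonyloxy)-4,6-dimethoxyphenyl]magnesium chloride | COc1cc(OC)c([Mg]Cl)c(OS(=O)(=O)c2ccc(Cl)cc2)c1 | intermediate
8 | 3,5-dimethoxybenzyne | COC1=CC(OC)=CC#C1 | intermediate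
9 | (2-heneicosyl-4,6-dimethoxyphenyl)magnesium bromide | CCCCCCCCCCCCCCCCCCCCCc1cc(OC)cc(OC)c1[Mg]Br | intermediate
10 | dimethyl (2-heneicosyl-4,6-dimethoxyphenyl)boronate | CCCCCCCCCCCCCCCCCCCCCc1cc(OC)cc(OC)c1B(OC)OC | intermediate
11 | (2-heneicosyl-4,6-dimethoxyphenyl)boronic acid | CCCCCCCCCCCCCCCCCCCCCc1cc(OC)cc(OC)c1B(O)O | intermediate
12 | 6-n-heneicosyl-2,4-dimethoxyphenol | CCCCCCCCCCCCCCCCCCCCCc1cc(OC)cc(OC)c1O | target

**Step count**

Total steps: 5. Longest linear sequence: 4 steps (steps 1, 2, 4 and 5 from 1); step 3 is a one-step side branch.

**Steps most likely to fail**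

Step 4. The aryne may be captured by aryl magnesium species instead of the alkyl Grignard reagent, the alkyl group may add with the wrong orientation, or the hindered arylmagnesium may be protonated before it reaches boron. The fallback builds the same boronic acid without an aryne and sets out from 1, 5 and 6. Phenol 1 is converted with Tf2O and pyridine into 3,5-dimethoxyphenyl trifluoromethanesulfonate F1. Kumada coupling of F1 with 5 under Pd(dppf)Cl2 (divalent palladium) in THF should give 1-heneicosyl-3,5-dimethoxybenzene F2. NBS in MeCN at 0 °C should brominate the ring carbon between the chain and a methoxy group, para to the other methoxy group, to give 2-bromo-1-heneicosyl-3,5-dimethoxybenzene F3. Bromine–lithium exchange with n-BuLi in THF at −40 °C gives (2-heneicosyl-4,6-dimethoxyphenyl)lithium F4, which is quenched with 6 and hydrolysed through boronate 10. The fallback rejoins the route at 11.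

Step 5. Boron may be lost by protodeboronation of the electron-rich, doubly ortho-substituted boronic acid during work-up or in the alkaline medium before oxidation overtakes it, and the electron-rich phenol may be oxidised further. The fallback delivers oxygen to the aryl magnesium directly and avoids boron. It sets out from arylmagnesium bromide 9, generated as in step 4, which is treated at −40 °C to rt with 2-(phenylsulfonyl)-3-phenyloxaziridine in an electrophilic hydroxylation of the Grignard reagent. This gives bromomagnesium 2-heneicosyl-4,6-dimethoxyphenoxide F5, and mild acidic work-up releases the phenol. The fallback rejoins the route at 12.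

Step 2. Iodination may occur at the carbon between the two methoxy groups, or twice. The fallback fixes the position by directed ortho-lithiation and sets out from 1. MOMCl and iPr2NEt give 1-(methoxymethoxy)-3,5-dimethoxybenzene F6. n-BuLi in THF at 0 °C should lithiate between the MOM ether, the stronger directing group, and a methoxy group to give [2-(methoxymethoxy)-4,6-dimethoxyphenyl]lithium F7. Iodine at −78 °C gives 2-iodo-1-(methoxymethoxy)-3,5-dimethoxybenzene F8, and HCl in MeOH removes the acetal to give 2-iodo-3,5-dimethoxyphenol F9. Sulfonylation under the conditions of step 1 rejoins the route at 3.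

**Further compounds**

F1 | step 4 | 3,5-dimethoxyphenyl trifluoromethanesulfonate | COc1cc(OC)cc(OS(=O)(=O)C(F)(F)F)c1
F2 | step 4 | 1-heneicosyl-3,5-dimethoxybenzene | CCCCCCCCCCCCCCCCCCCCCc1cc(OC)cc(OC)c1
F3 | step 4 | 2-bromo-1-heneicosyl-3,5-dimethoxybenzene | CCCCCCCCCCCCCCCCCCCCCc1cc(OC)cc(OC)c1Br
F4 | step 4 | (2-heneicosyl-4,6-dimethoxyphenyl)lithium | CCCCCCCCCCCCCCCCCCCCCc1cc(OC)cc(OC)c1[Li]
F5 | step 5 | bromomagnesium 2-heneicosyl-4,6-dimethoxyphenoxide | CCCCCCCCCCCCCCCCCCCCCc1cc(OC)cc(OC)c1O[Mg]Br
F6 | step 2 | 1-(methoxymethoxy)-3,5-dimethoxybenzene | COCOc1cc(OC)cc(OC)c1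
F7 | step 2 | [2-(methoxymethoxy)-4,6-dimethoxyphenyl]lithium | COCOc1cc(OC)cc(OC)c1[Li]
F8 | step 2 | 2-iodo-1-(methoxymethoxy)-3,5-dimethoxybenzene | COCOc1cc(OC)cc(OC)c1I
F9 | step 2 | 2-iodo-3,5-dimethoxyphenol | COc1cc(O)c(I)c(OC)c1
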